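A direct plan would couple the iodophenol A1 (2-iodo-4-methoxy-3,5-bis(methoxymethoxy)phenol), carbon monoxide and the side-chain-bearing arylacetylene A2 under palladium catalysis and close ring C in the same flask to give flavone A3.
It would then remove both MOM groups, benzylate O7, methylate O5 to reach A4, hydroxylate C3 and hydrogenolyse the benzyl ethers.
Its weakest step would be the C3 hydroxylation of A4 (lithium amide, borate, peroxide): a strong-base step on the most advanced material that forms no skeletal bond and can also metalate benzylic positions or open the pyranone.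
Next would come the ether exchange on ring A (MOM removal, mono-benzylation of O7, methylation of the chelated O5): three steps with no gain in complexity, needed only because ring A entered with the wrong ether pattern.
Third would be the carbonylative coupling and cyclisation, which has to win over direct alkyne coupling and over five-membered aurone closure under CO pressure.
The stereocentre would also pass through the α-methyl aldehyde A5, which can epimerise before its olefination.

**Plan of the new route**
The retrosynthesis cuts, in this order, C7–C8 (ring A, Claisen condensation), C4a–C5 (Negishi coupling of a C5–C6–C7 dimethoxyacrylate), C2–C1' (Negishi coupling of ring B) and the benzylic C–C bond of the side chain.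
Ring C is never closed: O1, C2, C3–OH, C4=O, C4a, C8a and C8 are bought together as allomaltol (5-hydroxy-2-methyl-4H-pyran-4-one); ring B is joined as a finished arene and ring A arises last.
The feature used is that C8 is the 2-methyl group of a γ-pyrone, vinylogously acidic through C8a=C4a–C4=O, and sits next to the free position C4a, so an ester (C7) tethered at C4a lies within reach of the C8 carbanion.
O3 is present from the start, O5 and O6 enter as methyl ethers on the acrylate and O7 is born as a free phenol from the ester carbonyl, so neither a late C3 oxidation nor an ether exchange on ring A is needed.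
No carbon monoxide and no flavone-versus-aurone closure occur, and the stereocentre comes from a bromo alcohol whose stereogenic carbon carries no acidic hydrogen.

Key step: step 9

Remark: atom labels O1 to C8a refer to the flavonol numbering of the target, while pyranone intermediates are named by pyran numbering. Compound 16 is taken as its Z isomer (β-methoxy group trans to the ester), the usual outcome of this O-methylation; the E isomer would serve as well, because step 9 corrects the alkene geometry.

Step 1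
Reactants: 1 (R)-3-bromo-2-methylpropan-1-ol
Product: 2 (R)-[(3-bromo-2-methylpropoxy)methyl]benzene
Conditions: benzyl 2,2,2-trichloroacetimidate (1.3 equiv), TfOH (5 mol %), CH2Cl2/cyclohexane, 0 °C → rt
Reagents that add atoms: benzyl 2,2,2-trichloroacetimidate, N=C(OCc1ccccc1)C(Cl)(Cl)Cl
Why: Acid-catalysed O-benzylation with the trichloroacetimidate keeps the medium free of base, so the bromo alcohol can neither cyclise nor eliminate, and the stereocentre, which carries no acidic hydrogen, is untouched.

Step 2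
Reactants: 2 (R)-[(3-bromo-2-methylpropoxy)methyl]benzene; 3 4-bromo-2-(bromomethyl)-1-methoxybenzene
Product: 5 2-[(3S)-4-(benzyloxy)-3-methylbutyl]-4-bromo-1-methoxybenzene, via Grignard reagent 4 (not isolated)
Conditions: 2 (1.3 equiv), Mg, THF, 40 °C; then 3, Li2CuCl4 (3 mol %), THF, −78 → 0 °C
Reagents that add atoms: magnesium, [Mg] (metal of intermediate 4 only; all atoms of 5 come from 2 and 3)
Why: Copper-catalysed cross-coupling of a primary alkyl Grignard reagent with a benzylic bromide is much faster than any reaction at the aryl bromide, and the stereocentre is β to magnesium and cannot epimerise (the descriptor changes from R to S only because the priorities change).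

Step 3
Reactants: 6 5-hydroxy-2-methyl-4H-pyran-4-one (allomaltol)
Product: 7 2-bromo-3-hydroxy-6-methyl-4H-pyran-4-one
Conditions: N-bromosuccinimide (1.05 equiv), MeCN, 0 °C → rt, dark
Reagents that add atoms: N-bromosuccinimide, O=C1CCC(=O)N1Br
Why: Electrophilic bromination of the enolic 3-hydroxy-4-pyranone should take place ortho to the hydroxyl group (the future C2), the position at which kojic acid and allomaltol accept electrophiles.

Step 4
Reactants: 7 2-bromo-3-hydroxy-6-methyl-4H-pyran-4-one
Product: 8 3-(benzyloxy)-2-bromo-6-methyl-4H-pyran-4-one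
Conditions: BnBr (1.2 equiv), K2CO3 (1.5 equiv), acetone, rt → 40 °C
Reagents that add atoms: benzyl bromide, BrCc1ccccc1
Why: Williamson etherification of the acidic enolic hydroxyl; the benzyl group masks the future 3-hydroxyl during the organometallic steps and falls in the final hydrogenolysis.

Step 5
Reactants: 5 2-[(3S)-4-(benzyloxy)-3-methylbutyl]-4-bromo-1-methoxybenzene; 8 3-(benzyloxy)-2-bromo-6-methyl-4H-pyran-4-one
Product: 11 3-(benzyloxy)-2-{3-[(3S)-4-(benzyloxy)-3-methylbutyl]-4-methoxyphenyl}-6-methyl-4H-pyran-4-one, via aryllithium 9 (not isolated), via arylzinc chloride 10 (not isolated)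
Conditions: 5 (1.1 equiv), n-BuLi (1.1 equiv), THF, −78 °C; ZnCl2 (1.2 equiv), −78 °C → rt; then 8, Pd(PPh3)4 (3 mol %), THF, 50 °C
Reagents that add atoms: n-butyllithium, [Li]CCCC (lithium of intermediate 9 only); zinc dichloride, Cl[Zn]Cl (zinc and chlorine of intermediate 10 only)
Why: Negishi coupling, in which bromine–lithium exchange and transmetalation give a non-basic arylzinc that tolerates the acidic 6-methyl group of 8 and couples at the C2–Br bond, a vinylogous acyl bromide that adds readily to zerovalent palladium.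

Step 6
Reactants: 11 3-(benzyloxy)-2-{3-[(3S)-4-(benzyloxy)-3-methylbutyl]-4-methoxyphenyl}-6-methyl-4H-pyran-4-one
Product: 12 3-(benzyloxy)-2-{3-[(3S)-4-(benzyloxy)-3-methylbutyl]-4-methoxyphenyl}-5-iodo-6-methyl-4H-pyran-4-one
Conditions: I2 (0.6 equiv), (NH4)2Ce(NO3)6 (1.1 equiv), MeCN, 60 °C
Reagents that add atoms: iodine, II
Why: Oxidative electrophilic iodination, which in 2-aryl-4-pyranones such as methoxyflavones goes to the free α-carbon of the pyranone and not to a methoxyphenyl ring deactivated by conjugation with the enone; C5 (the future C4a) is the only free α-position of 11.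

Step 7
Reactants: 13 methyl methoxyacetate; 14 methyl formate
Product: 16 methyl (Z)-2,3-dimethoxyacrylate, via sodium enolate 15 (not isolated)
Conditions: NaOMe (1.1 equiv), 14 (1.5 equiv), toluene, 0 °C → rt; then Me2SO4 (1.1 equiv), DMF, rt; distillation
Reagents that add atoms: dimethyl sulfate, COS(=O)(=O)OC; sodium methoxide, [Na+].[O-]C (sodium of intermediate 15 only)
Why: Crossed Claisen formylation of the ester enolate with methyl formate and O-methylation of the resulting formyl ester enolate by the hard electrophile dimethyl sulfate, the standard entry to β-methoxyacrylates.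

Step 8
Reactants: 16 methyl (Z)-2,3-dimethoxyacrylate; 12 3-(benzyloxy)-2-{3-[(3S)-4-(benzyloxy)-3-methylbutyl]-4-methoxyphenyl}-5-iodo-6-methyl-4H-pyran-4-one
Product: 18 methyl (Z)-3-[5-(benzyloxy)-6-{3-[(3S)-4-(benzyloxy)-3-methylbutyl]-4-methoxyphenyl}-2-methyl-4-oxo-4H-pyran-3-yl]-2,3-dimethoxyacrylate, via alkenylzinc chloride 17 (not isolated)
Conditions: 16 (1.5 equiv), TMPZnCl·LiCl (1.6 equiv), THF, 25 °C; then 12, Pd(OAc)2 (3 mol %), SPhos (6 mol %), THF, 50 °C
Reagents that add atoms: (2,2,6,6-tetramethylpiperidin-1-yl)zinc chloride–lithium chloride, CC1(C)CCCC(C)(C)N1[Zn]Cl.[Li+].[Cl-] (zinc and chlorine of intermediate 17 only)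
Why: Directed zincation of the β-alkoxyacrylate at its only vinylic hydrogen (cis to the ester) by the hindered zinc amide, then Negishi coupling with retention of alkene geometry, which should place pyranone and ester cis; the alkenylzinc is too weakly basic to deprotonate the 2-methyl group of 12.

Step 9
Reactants: 18 methyl (Z)-3-[5-(benzyloxy)-6-{3-[(3S)-4-(benzyloxy)-3-methylbutyl]-4-methoxyphenyl}-2-methyl-4-oxo-4H-pyran-3-yl]-2,3-dimethoxyacrylate
Product: 21 3-(benzyloxy)-2-{3-[(3S)-4-(benzyloxy)-3-methylbutyl]-4-methoxyphenyl}-7-hydroxy-5,6-dimethoxy-4H-chromen-4-one, via lithium dienolate 19 (not isolated), via dienone 20 (not isolated)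
Conditions: LiN(SiMe3)2 (2.5 equiv), THF, −78 → 0 °C; 1 M aq HCl to pH 4
Reagents that add atoms: lithium bis(trimethylsilyl)amide, C[Si](C)(C)N([Li])[Si](C)(C)C (lithium of intermediate 19 only)
Why: The amide base removes a proton from the 2-methyl group of the γ-pyrone (C8), the most acidic C–H of 18, to give the cross-conjugated dienolate 19, whose exocyclic carbon adds to the ester carbonyl (C7) held cis on the C5=C6 double bond; methoxide leaves and dienone 20 enolises to the phenol. The closest known reaction type is the Claisen (Dieckmann) condensation of γ-pyrone and o-toluate methyl anions with esters, as in biomimetic polyketide aromatisations and the Staunton–Weinreb annulation. Ring A closes through C7–C8 in a 6-(enolendo)-exo-trig mode, and aromatisation to the phenoxide makes the closure irreversible. No stereocentre is formed and the side-chain stereocentre is remote from every reacting site. The step needs C-acylation in place of O-acylation at the dienolate oxygen, secured because methoxide can reopen an enol lactone but not the phenoxide, and a cis relation of pyranone and ester, secured by the retentive coupling of step 8 and by methoxide addition–elimination that interconverts the alkene isomers. O7 arises free from the ester carbonyl while O5 and O6 are already methyl ethers, so the ether pattern of ring A needs no later adjustment.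

Step 10
Reactants: 21 3-(benzyloxy)-2-{3-[(3S)-4-(benzyloxy)-3-methylbutyl]-4-methoxyphenyl}-7-hydroxy-5,6-dimethoxy-4H-chromen-4-one
Product: 22 3,7-dihydroxy-2-{3-[(3S)-4-hydroxy-3-methylbutyl]-4-methoxyphenyl}-5,6-dimethoxy-4H-chromen-4-one
Conditions: H2 (1 atm), Pd(OH)2/C, EtOAc/MeOH, rt
Reagents that add atoms: none
Why: Catalytic hydrogenolysis cleaves both benzylic C–O bonds (the enol benzyl ether at C3 and the primary alkyl benzyl ether), while the aromatic flavonol nucleus and the stereocentre should not be affected at atmospheric pressure.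

**Compound list**

1 | (R)-3-bromo-2-methylpropan-1-ol | BrC[C@H](C)CO | starting material
2 | (R)-[(3-bromo-2-methylpropoxy)methyl]benzene | BrC[C@H](C)COCc1ccccc1 | intermediate
3 | 4-bromo-2-(bromomethyl)-1-methoxybenzene | COc1ccc(Br)cc1CBr | starting material
4 | (R)-[3-(benzyloxy)-2-methylpropyl]magnesium bromide | Br[Mg]C[C@H](C)COCc1ccccc1 | intermediate
5 | 2-[(3S)-4-(benzyloxy)-3-methylbutyl]-4-bromo-1-methoxybenzene | COc1ccc(Br)cc1CC[C@H](C)COCc1ccccc1 | intermediate
6 | 5-hydroxy-2-methyl-4H-pyran-4-one (allomaltol) | Cc1cc(=O)c(O)co1 | starting material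
7 | 2-bromo-3-hydroxy-6-methyl-4H-pyran-4-one | Cc1cc(=O)c(O)c(Br)o1 | intermediate
8 | 3-(benzyloxy)-2-bromo-6-methyl-4H-pyran-4-one | Cc1cc(=O)c(OCc2ccccc2)c(Br)o1 | intermediate
9 | {3-[(3S)-4-(benzyloxy)-3-methylbutyl]-4-methoxyphenyl}lithium | [Li]c1ccc(OC)c(CC[C@H](C)COCc2ccccc2)c1 | intermediate
10 | chloro{3-[(3S)-4-(benzyloxy)-3-methylbutyl]-4-methoxyphenyl}zinc | Cl[Zn]c1ccc(OC)c(CC[C@H](C)COCc2ccccc2)c1 | intermediate
11 | 3-(benzyloxy)-2-{3-[(3S)-4-(benzyloxy)-3-methylbutyl]-4-methoxyphenyl}-6-methyl-4H-pyran-4-one | Cc1cc(=O)c(OCc2ccccc2)c(-c2ccc(OC)c(CC[C@H](C)COCc3ccccc3)c2)o1 | intermediate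
12 | 3-(benzyloxy)-2-{3-[(3S)-4-(benzyloxy)-3-methylbutyl]-4-methoxyphenyl}-5-iodo-6-methyl-4H-pyran-4-one | Cc1oc(-c2ccc(OC)c(CC[C@H](C)COCc3ccccc3)c2)c(OCc2ccccc2)c(=O)c1I | intermediate
13 | methyl methoxyacetate | COCC(=O)OC | starting material
14 | methyl formate | COC=O | starting material
15 | sodium 2,3-dimethoxy-3-oxoprop-1-en-1-olate (geometry not defined) | [Na+].[O-]C=C(OC)C(=O)OC | intermediate
16 | methyl (Z)-2,3-dimethoxyacrylate | CO/C=C(\OC)C(=O)OC | intermediate
17 | chloro[(E)-1,2,3-trimethoxy-3-oxoprop-1-en-1-yl]zinc | CO/C([Zn]Cl)=C(\OC)C(=O)OC | intermediate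
18 | methyl (Z)-3-[5-(benzyloxy)-6-{3-[(3S)-4-(benzyloxy)-3-methylbutyl]-4-methoxyphenyl}-2-methyl-4-oxo-4H-pyran-3-yl]-2,3-dimethoxyacrylate | COC(=O)/C(OC)=C(/OC)c1c(C)oc(-c2ccc(OC)c(CC[C@H](C)COCc3ccccc3)c2)c(OCc2ccccc2)c1=O | intermediate
19 | lithium 5-(benzyloxy)-6-{3-[(3S)-4-(benzyloxy)-3-methylbutyl]-4-methoxyphenyl}-2-methylidene-3-[(Z)-1,2,3-trimethoxy-3-oxoprop-1-en-1-yl]-2H-pyran-4-olate | C=C1OC(-c2ccc(OC)c(CC[C@H](C)COCc3ccccc3)c2)=C(OCc2ccccc2)C(O[Li])=C1/C(OC)=C(/OC)C(=O)OC | intermediate
20 | 3-(benzyloxy)-2-{3-[(3S)-4-(benzyloxy)-3-methylbutyl]-4-methoxyphenyl}-5,6-dimethoxy-4H-chromene-4,7(8H)-dione | COC1=C(OC)C(=O)CC2=C1C(=O)C(OCc1ccccc1)=C(-c1ccc(OC)c(CC[C@H](C)COCc3ccccc3)c1)O2 | intermediate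
21 | 3-(benzyloxy)-2-{3-[(3S)-4-(benzyloxy)-3-methylbutyl]-4-methoxyphenyl}-7-hydroxy-5,6-dimethoxy-4H-chromen-4-one | COc1ccc(-c2oc3cc(O)c(OC)c(OC)c3c(=O)c2OCc2ccccc2)cc1CC[C@H](C)COCc1ccccc1 | intermediate
22 | 3,7-dihydroxy-2-{3-[(3S)-4-hydroxy-3-methylbutyl]-4-methoxyphenyl}-5,6-dimethoxy-4H-chromen-4-one | COc1ccc(-c2oc3cc(O)c(OC)c(OC)c3c(=O)c2O)cc1CC[C@H](C)CO | target

**Step count and risks**

Total step count: 10. Longest linear sequence: 7 steps (steps 1, 2, 5, 6, 8, 9, 10 from compound 1, or steps 3, 4, 5, 6, 8, 9, 10 from compound 6).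

The three steps most likely to fail:

Step 8. Transmetalation and reductive elimination at the hindered C–I bond (flanked by the carbonyl and the methyl-bearing carbon) may be slow for a coupling that forms a tetrasubstituted alkene, so that protodeiodination of 12 or homocoupling of the alkenylzinc takes over. Fallback: setting out from 12, a palladium-catalysed carbonylative coupling with potassium methyl 2-methoxymalonate (Pd(dba)2, Xantphos, CO 1 atm, MgCl2, Et3N, THF, 60 °C) should give, after loss of CO2, the β-keto ester methyl 3-[5-(benzyloxy)-6-{3-[(3S)-4-(benzyloxy)-3-methylbutyl]-4-methoxyphenyl}-2-methyl-4-oxo-4H-pyran-3-yl]-2-methoxy-3-oxopropanoate F1 (epimers at the methoxy-bearing carbon). O-Methylation of its enolate (Me2SO4, K2CO3, acetone) should give 18 together with its alkene isomer methyl (E)-3-[5-(benzyloxy)-6-{3-[(3S)-4-(benzyloxy)-3-methylbutyl]-4-methoxyphenyl}-2-methyl-4-oxo-4H-pyran-3-yl]-2,3-dimethoxyacrylate F2. The mixture comes back to the route at 18, since step 9 takes both isomers.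

Step 6. Site selectivity of the electrophilic iodination may be lost (attack on ring B ortho to its methoxy group), or the cerium salt may oxidise the benzylic positions. Fallback: setting out from 8, iodination before ring B is present (N-iodosuccinimide, CF3CO2H, MeCN) should give 3-(benzyloxy)-2-bromo-5-iodo-6-methyl-4H-pyran-4-one F3. The alkenylzinc 17 should then couple first at the weaker C–I bond (Pd(PPh3)4, THF, rt) to give methyl (Z)-3-[5-(benzyloxy)-6-bromo-2-methyl-4-oxo-4H-pyran-3-yl]-2,3-dimethoxyacrylate F4, and the arylzinc 10 should couple at the remaining C–Br bond under the conditions of step 5. This comes back to the route at 18.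

Step 9. The dienolate may be acylated at oxygen and stay there, or amide and methoxide may add to the pyranone and open it before the carbon–carbon bond forms. Fallback: setting out from 18, ester cleavage (Me3SnOH, 1,2-dichloroethane, 70 °C) should give (Z)-3-[5-(benzyloxy)-6-{3-[(3S)-4-(benzyloxy)-3-methylbutyl]-4-methoxyphenyl}-2-methyl-4-oxo-4H-pyran-3-yl]-2,3-dimethoxyacrylic acid F5. 1,1'-Carbonyldiimidazole should convert it to the acyl imidazole 5-(benzyloxy)-6-{3-[(3S)-4-(benzyloxy)-3-methylbutyl]-4-methoxyphenyl}-3-[(Z)-3-(1H-imidazol-1-yl)-1,2-dimethoxy-3-oxoprop-1-en-1-yl]-2-methyl-4H-pyran-4-one F6. Soft enolisation of the 2-methyl group (MgBr2·OEt2, i-Pr2NEt, CH2Cl2) should then close ring A with this stronger acyl donor and without a strong base, which comes back to the route at 21.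

**Further compounds**

F1 | step 8 | methyl 3-[5-(benzyloxy)-6-{3-[(3S)-4-(benzyloxy)-3-methylbutyl]-4-methoxyphenyl}-2-methyl-4-oxo-4H-pyran-3-yl]-2-methoxy-3-oxopropanoate | COC(=O)C(OC)C(=O)c1c(C)oc(-c2ccc(OC)c(CC[C@H](C)COCc3ccccc3)c2)c(OCc2ccccc2)c1=O
F2 | step 8 | methyl (E)-3-[5-(benzyloxy)-6-{3-[(3S)-4-(benzyloxy)-3-methylbutyl]-4-methoxyphenyl}-2-methyl-4-oxo-4H-pyran-3-yl]-2,3-dimethoxyacrylate | COC(=O)/C(OC)=C(\OC)c1c(C)oc(-c2ccc(OC)c(CC[C@H](C)COCc3ccccc3)c2)c(OCc2ccccc2)c1=O
F3 | step 6 | 3-(benzyloxy)-2-bromo-5-iodo-6-methyl-4H-pyran-4-one | Cc1oc(Br)c(OCc2ccccc2)c(=O)c1I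
F4 | step 6 | methyl (Z)-3-[5-(benzyloxy)-6-bromo-2-methyl-4-oxo-4H-pyran-3-yl]-2,3-dimethoxyacrylate | COC(=O)/C(OC)=C(/OC)c1c(C)oc(Br)c(OCc2ccccc2)c1=O
F5 | step 9 | (Z)-3-[5-(benzyloxy)-6-{3-[(3S)-4-(benzyloxy)-3-methylbutyl]-4-methoxyphenyl}-2-methyl-4-oxo-4H-pyran-3-yl]-2,3-dimethoxyacrylic acid | OC(=O)/C(OC)=C(/OC)c1c(C)oc(-c2ccc(OC)c(CC[C@H](C)COCc3ccccc3)c2)c(OCc2ccccc2)c1=O
F6 | step 9 | 5-(benzyloxy)-6-{3-[(3S)-4-(benzyloxy)-3-methylbutyl]-4-methoxyphenyl}-3-[(Z)-3-(1H-imidazol-1-yl)-1,2-dimethoxy-3-oxoprop-1-en-1-yl]-2-methyl-4H-pyran-4-one | O=C(/C(OC)=C(/OC)c1c(C)oc(-c2ccc(OC)c(CC[C@H](C)COCc3ccccc3)c2)c(OCc2ccccc2)c1=O)n1ccnc1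
A1 | direct plan | 2-iodo-4-methoxy-3,5-bis(methoxymethoxy)phenol | COCOc1cc(O)c(I)c(OCOC)c1OC
A2 | direct plan | 2-[(3S)-4-(benzyloxy)-3-methylbutyl]-4-ethynyl-1-methoxybenzene | C#Cc1ccc(OC)c(CC[C@H](C)COCc2ccccc2)c1
A3 | direct plan | 2-{3-[(3S)-4-(benzyloxy)-3-methylbutyl]-4-methoxyphenyl}-6-methoxy-5,7-bis(methoxymethoxy)-4H-chromen-4-one | COCOc1cc2oc(-c3ccc(OC)c(CC[C@H](C)COCc4ccccc4)c3)cc(=O)c2c(OCOC)c1OC
A4 | direct plan | 7-(benzyloxy)-2-{3-[(3S)-4-(benzyloxy)-3-methylbutyl]-4-methoxyphenyl}-5,6-dimethoxy-4H-chromen-4-one | COc1c(OCc2ccccc2)cc2oc(-c3ccc(OC)c(CC[C@H](C)COCc4ccccc4)c3)cc(=O)c2c1OC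
A5 | direct plan | (R)-3-(benzyloxy)-2-methylpropanal | O=C[C@H](C)COCc1ccccc1
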